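Retrosynthesis (side chain numbered C1'–C12' outward from the ring): the first cut is C6'–C7', in the middle of the saturated run, giving two carboxylic acids whose CO2H groups serve as traceless handles. Further cuts are C12'–S, then C1'–C2' and C3'–CH3 (alkyne carbometalation), and last the γ-pyrone at O1–C2, C5–C6 and C3–C4.
Forward: methyl methoxyacetate, propionyl chloride and an acetyl unit give a triketide that closes the only ring. O-methylation, chlorination at C1', coupling with the alkenylalane from hex-5-yn-1-ol and oxidation give the head acid. The tail acid comes in one step from 7-bromoheptanoic acid, and the last step joins the two acids.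
Enabling feature: C6' and C7' are two unactivated primary CH2 groups of like polarity. C6' lies three CH2 from C3', so its radical is a pent-4-enyl radical toward C2'=C3', open only to slow 4-exo or 5-endo closure, and C7' lies six CH2 from S. The ring O1/C2–C6 is fully substituted and hard to reduce, so both radicals can be paired on nickel.
Stereochemistry: there is no stereocentre. The only stereo-element, (E)-C2'=C3', comes from syn-carboalumination and a stereoretentive cross-coupling and is not touched afterwards.

Key step: step 8

Remark: the molecule is achiral, so "single enantiomer" is read as the single (E) isomer drawn.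

Step 1
Reactants: 1 methyl methoxyacetate; 2 propionyl chloride
Product: 4 methyl 2-methoxy-3-oxopentanoate (racemic, labile centre), via lithium enolate 3 (not isolated)
Conditions: LDA (2 equiv), 1 (2 equiv), THF, −78 °C; then 2 (1 equiv), −78 → 0 °C; aq. NH4Cl
Reagents that add atoms: none
Why: Crossed Claisen acylation: the chelated lithium enolate 3 should be C-acylated by the acid chloride while the second equivalent of 3 takes up the acidic proton of 4, and the new C2 centre is configurationally labile and becomes sp2 in step 2.

Step 2
Reactants: 4 methyl 2-methoxy-3-oxopentanoate; 5 N-methoxy-N-methylacetamide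
Product: 8 4-hydroxy-3-methoxy-5,6-dimethyl-2H-pyran-2-one, via dilithio dianion 6 (not isolated), via diketo ester 7 (not isolated)
Conditions: LDA (2.2 equiv), THF, −78 → 0 °C; 5, −78 °C → rt; 1 M HCl; crude 7, DBU, PhMe, rt → 60 °C; 1 M HCl
Reagents that add atoms: none
Why: γ-Acylation of a β-keto ester dianion by a Weinreb amide (the chelated tetrahedral adduct prevents over-addition) followed by base-induced lactonisation of the C5 enol oxygen onto the ester (6-exo-trig, loss of methanol) is the standard triketide route to 4-hydroxy-2-pyrones, and both sp3 centres of 7 end as ring sp2 carbons.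

Step 3
Reactants: 8 4-hydroxy-3-methoxy-5,6-dimethyl-2H-pyran-2-one
Product: 9 2,3-dimethoxy-5,6-dimethyl-4H-pyran-4-one
Conditions: MeOTf (2 equiv), CH2Cl2, rt; sat. aq. NaHCO3
Reagents that add atoms: methyl trifluoromethanesulfonate, COS(=O)(=O)C(F)(F)F
Why: O-Alkylation with a hard, neutral methylating agent: the lactone carbonyl oxygen at C2 is the most basic site, so its methylation and loss of the 4-OH proton should give the 2-methoxy-4-pyrone instead of the 4-methoxy-2-pyrone favoured under basic alkylation.

Step 4
Reactants: 9 2,3-dimethoxy-5,6-dimethyl-4H-pyran-4-one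
Product: 11 6-(chloromethyl)-2,3-dimethoxy-5-methyl-4H-pyran-4-one, via lithium dienolate 10 (not isolated)
Conditions: LiHMDS (1.05 equiv), THF, −78 °C; cannulated into C2Cl6 (1.5 equiv), THF, −78 °C; aq. NH4Cl
Reagents that add atoms: hexachloroethane, ClC(Cl)(Cl)C(Cl)(Cl)Cl
Why: Lateral (vinylogous) deprotonation and positive-chlorine transfer from hexachloroethane, the method known for 6-methyl-1,3-dioxin-4-ones: only the C6 methyl is conjugated with the C4 carbonyl through C5=C6, and attack of 10 through its exocyclic carbon restores the pyrone, while inverse addition keeps 10 away from the product chloride.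

Step 5
Reactants: 11 6-(chloromethyl)-2,3-dimethoxy-5-methyl-4H-pyran-4-one; 12 hex-5-yn-1-ol
Product: 14 6-[(2E)-7-hydroxy-3-methylhept-2-en-1-yl]-2,3-dimethoxy-5-methyl-4H-pyran-4-one, via alkenylalane 13 (not isolated)
Conditions: 12 (1.3 equiv), Me3Al (3 equiv), Cp2ZrCl2 (25 mol %), CH2Cl2, 0 °C → rt; volatiles and excess Me3Al removed in vacuo; THF, 11 (1 equiv), NiCl2(PPh3)2/n-BuLi (5/10 mol %), 0 °C → rt; cold 1 M HCl
Reagents that add atoms: trimethylaluminium, C[Al](C)C
Why: Zirconium-catalysed syn-carboalumination (Negishi) puts CH3 on the internal and aluminium on the terminal alkyne carbon on the same side, and the nickel(0)-catalysed coupling of the alkenylalane with a benzylic-type chloride, known even for chloromethyl quinones that carry the same methoxy/carbonyl array, goes with retention, so that C2'=C3' is set as E.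

Step 6
Reactants: 14 6-[(2E)-7-hydroxy-3-methylhept-2-en-1-yl]-2,3-dimethoxy-5-methyl-4H-pyran-4-one
Product: 16 (5E)-7-(5,6-dimethoxy-3-methyl-4-oxo-4H-pyran-2-yl)-5-methylhept-5-enoic acid, via aldehyde 15 (not isolated)
Conditions: TEMPO (20 mol %), PhI(OAc)2 (2.2 equiv), MeCN–H2O 1:1, rt
Reagents that add atoms: water, O
Why: TEMPO/PhI(OAc)2 oxidation in aqueous acetonitrile: the oxoammonium ion oxidises only the primary alcohol, first to 15 and then through its hydrate to the acid, in a weakly acidic medium that leaves the trisubstituted alkene, the doubly activated C1' methylene and the 2-methoxy-4-pyrone alone.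

Step 7
Reactants: 17 7-bromoheptanoic acid
Product: 18 7-(acetylsulfanyl)heptanoic acid
Conditions: KSAc (1.2 equiv), DMF, rt; dilute HCl
Reagents that add atoms: potassium thioacetate, CC(=O)[S-].[K+]
Why: SN2 displacement of a primary bromide by the soft thioacetate anion, which is too weak a base to be quenched by the free carboxylic acid.

Step 8
Reactants: 16 (5E)-7-(5,6-dimethoxy-3-methyl-4-oxo-4H-pyran-2-yl)-5-methylhept-5-enoic acid; 18 7-(acetylsulfanyl)heptanoic acid
Product: 21 lehualide C, via head NHPI ester 19 (not isolated), via tail NHPI ester 20 (not isolated)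
Conditions: 16 (1 equiv), 18 (3 equiv), N-hydroxyphthalimide (4 equiv), DIC (4 equiv), DMF, rt, 2 h; then NiCl2·6H2O (20 mol %), 4,4′,4″-tri-tert-butyl-2,2′:6′,2″-terpyridine (20 mol %), NaI, DMF, undivided cell, Zn(+)/RVC(−), constant current, rt; aq. NH4Cl
Reagents that add atoms: none
Why: DIC condenses each acid with N-hydroxyphthalimide to 19 and 20; cathodically generated low-valent (terpyridine)nickel passes one electron into the phthalimide of either ester, the N–O bond breaks, CO2 is lost, and the primary radicals at C6' and C7' are collected one after the other on nickel to a dialkylnickel(III) species that forms C6'–C7' by reductive elimination, while the zinc anode supplies the two electrons. The closest known reaction type is the nickel-electrocatalytic doubly decarboxylative C(sp3)–C(sp3) cross-coupling of two redox-active esters, the reductive counterpart of the mixed Kolbe electrolysis, which is established for primary/primary pairs. Two carbons of like polarity (both partners are electron acceptors) are thus joined without an organometallic reagent, which matters because an alkylzinc or Grignard partner would transfer onto the thioacetate under nickel or palladium catalysis (Fukuyama-type ketone formation). No ring is closed and no stereocentre is formed, and (E)-C2'=C3' stays a spectator because the C6' radical is a pent-4-enyl radical with only the slow 4-exo and 5-endo closures open to it. Cross- versus homo-coupling is statistical and is secured by the threefold excess of the cheap acid 18 and by the large polarity gap between 21, the non-polar C12 bis(thioacetate) and the bis(pyrone) dimer. Chemoselectivity rests on potentials, since the N-acyloxyphthalimides accept an electron well before the S-alkyl thioacetate or the γ-pyrone, whose fully substituted ring also offers no C–H position for radical addition.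

Compound list
1 | methyl methoxyacetate | COCC(=O)OC | starting material
2 | propionyl chloride | CCC(=O)Cl | starting material
3 | lithium enolate of methyl methoxyacetate | COC=C(O[Li])OC | intermediate
4 | methyl 2-methoxy-3-oxopentanoate | CCC(=O)C(OC)C(=O)OC | intermediate
5 | N-methoxy-N-methylacetamide | CC(=O)N(C)OC | starting material
6 | dilithio dianion of 4 | CC=C(O[Li])C(OC)=C(O[Li])OC | intermediate
7 | methyl 2-methoxy-4-methyl-3,5-dioxohexanoate | CC(=O)C(C)C(=O)C(OC)C(=O)OC | intermediate
8 | 4-hydroxy-3-methoxy-5,6-dimethyl-2H-pyran-2-one | COc1c(O)c(C)c(C)oc1=O | intermediate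
9 | 2,3-dimethoxy-5,6-dimethyl-4H-pyran-4-one | COc1oc(C)c(C)c(=O)c1OC | intermediate
10 | lithium dienolate of 9 (6-methylidene-6H-pyran-4-olate) | C=C1OC(OC)=C(OC)C(O[Li])=C1C | intermediate
11 | 6-(chloromethyl)-2,3-dimethoxy-5-methyl-4H-pyran-4-one | COc1oc(CCl)c(C)c(=O)c1OC | intermediate
12 | hex-5-yn-1-ol | C#CCCCCO | starting material
13 | [(1E)-6-(dimethylalumanyloxy)-2-methylhex-1-en-1-yl]dimethylalane | C[Al](C)/C=C(\C)CCCCO[Al](C)C | intermediate
14 | 6-[(2E)-7-hydroxy-3-methylhept-2-en-1-yl]-2,3-dimethoxy-5-methyl-4H-pyran-4-one | COc1oc(C/C=C(\C)CCCCO)c(C)c(=O)c1OC | intermediate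
15 | (5E)-7-(5,6-dimethoxy-3-methyl-4-oxo-4H-pyran-2-yl)-5-methylhept-5-enal | COc1oc(C/C=C(\C)CCCC=O)c(C)c(=O)c1OC | intermediate
16 | (5E)-7-(5,6-dimethoxy-3-methyl-4-oxo-4H-pyran-2-yl)-5-methylhept-5-enoic acid | COc1oc(C/C=C(\C)CCCC(=O)O)c(C)c(=O)c1OC | intermediate
17 | 7-bromoheptanoic acid | OC(=O)CCCCCCBr | starting material
18 | 7-(acetylsulfanyl)heptanoic acid | CC(=O)SCCCCCCC(=O)O | intermediate
19 | N-phthalimidoyl ester of 16 | COc1oc(C/C=C(\C)CCCC(=O)ON2C(=O)c3ccccc3C2=O)c(C)c(=O)c1OC | intermediate
20 | N-phthalimidoyl ester of 18 | CC(=O)SCCCCCCC(=O)ON1C(=O)c2ccccc2C1=O | intermediate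
21 | lehualide C, S-[(10E)-12-(5,6-dimethoxy-3-methyl-4-oxo-4H-pyran-2-yl)-10-methyldodec-10-en-1-yl] ethanethioate | COc1oc(C/C=C(\C)CCCCCCCCCSC(C)=O)c(C)c(=O)c1OC | target

Total step count: 8. Longest linear sequence: 7 (steps 1–6 and 8).

Steps most likely to fail

Risk 1 (step 8): the two radicals pair statistically, so homocoupling and hydrogen abstraction from the solvent may consume the head acid. Further drains are a 1,5-hydrogen shift from the allylic C3' methyl to C6', and slow nickel insertion into the acyl–S bond, which would release thiolate and poison the catalyst. The fallback sets out from 11 and comes back at 21. It forms the same C6'–C7' bond by a two-electron alkyl–alkyl Suzuki–Miyaura coupling and brings in sulfur last. Pent-4-yn-1-ol is carboaluminated as in step 5 to the lower alkenylalane F1, which is coupled with 11 to the C6' alcohol F2. Appel bromination (CBr4, PPh3, CH2Cl2, 0 °C) gives the C6' bromide F3. 6-Chlorohex-1-ene and 9-BBN-H (THF, rt) give the B-(6-chlorohexyl)borane F4. Pd(OAc)2/PCy3, K3PO4·H2O, THF, rt should join F3 and F4 to the ω-chloride F5, since a primary chloride is inert under these conditions. KSAc with catalytic NaI in DMF at 50 °C (Finkelstein-assisted SN2) then gives 21.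

Risk 2 (step 5): Lewis-acidic aluminium species may bind to the C4 carbonyl/C3 methoxy array of the pyrone and cause demethylation. Methyl transfer to C1' may compete with alkenyl transfer, and the chloride may dimerise reductively on nickel. The fallback sets out from 13 and 11 and comes back at 14. It exchanges the roles of nucleophile and electrophile so that aluminium never meets the pyrone. The alane 13 is quenched with iodine (THF, −30 °C) to (5E)-6-iodo-5-methylhex-5-en-1-ol F6. Zinc dust/LiCl (THF, rt) inserts into 11 to give the pyronylmethylzinc chloride F7. Negishi coupling of F7 with F6 (Pd(OAc)2/SPhos, THF, rt, conditions under which benzylic zinc reagents tolerate a free hydroxyl) should give 14 with retention of the E geometry.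

Risk 3 (step 4): proton exchange between the dienolate and the more acidic product, alkylation of the dienolate by the newly formed chloride, and double chlorination may all erode the monochloride. The fallback sets out from 9 and comes back at 11, replacing the anionic halogenation by an oxidation/reduction sequence. Riley oxidation (SeO2, 1,4-dioxane, reflux) of the activated C6 methyl gives the pyrone carbaldehyde F8. NaBH4 in MeOH at 0 °C reduces only the aldehyde to the hydroxymethyl pyrone F9. SOCl2 in CH2Cl2 at 0 °C, the way kojic acid is turned into its chloride, gives 11.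

Further compounds
F1 | step 8 | [(1E)-5-(dimethylalumanyloxy)-2-methylpent-1-en-1-yl]dimethylalane | C[Al](C)/C=C(\C)CCCO[Al](C)C
F2 | step 8 | 6-[(2E)-6-hydroxy-3-methylhex-2-en-1-yl]-2,3-dimethoxy-5-methyl-4H-pyran-4-one | COc1oc(C/C=C(\C)CCCO)c(C)c(=O)c1OC
F3 | step 8 | 6-[(2E)-6-bromo-3-methylhex-2-en-1-yl]-2,3-dimethoxy-5-methyl-4H-pyran-4-one | COc1oc(C/C=C(\C)CCCBr)c(C)c(=O)c1OC
F4 | step 8 | 9-(6-chlorohexyl)-9-borabicyclo[3.3.1]nonane | ClCCCCCCB1C2CCCC1CCC2
F5 | step 8 | 6-[(2E)-12-chloro-3-methyldodec-2-en-1-yl]-2,3-dimethoxy-5-methyl-4H-pyran-4-one | COc1oc(C/C=C(\C)CCCCCCCCCCl)c(C)c(=O)c1OC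
F6 | step 5 | (5E)-6-iodo-5-methylhex-5-en-1-ol | I/C=C(\C)CCCCO
F7 | step 5 | [(5,6-dimethoxy-3-methyl-4-oxo-4H-pyran-2-yl)methyl]zinc chloride | COc1oc(C[Zn]Cl)c(C)c(=O)c1OC
F8 | step 4 | 5,6-dimethoxy-3-methyl-4-oxo-4H-pyran-2-carbaldehyde | COc1oc(C=O)c(C)c(=O)c1OC
F9 | step 4 | 6-(hydroxymethyl)-2,3-dimethoxy-5-methyl-4H-pyran-4-one | COc1oc(CO)c(C)c(=O)c1OC
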